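**Retrosynthetic overview**
1. The target is traced back to one hydride operation on Evans syn-aldol adduct 16, made from dihydrobenzofuran aldehyde 9 and arylacetyl imide 13; the aldol sets both side-chain stereocentres.
2. The dihydrofuran ring is opened at the C3–C3a bond: a 5-exo-trig aryl radical cyclisation with O2 capture of iodoaryl 1-arylallyl ether 6 forms that bond, the ring, C3 and the oxygen of the C3–CH2OH arm in one operation.
3. Enabling feature: C3a is the iodine-bearing carbon ortho to the ether oxygen O1 on the iodovanillin ring, and C3 is the internal carbon of the vinyl group on benzylic C2. The O1–C2 tether therefore places radical and alkene for a five-membered closure, and the C2 aryl group steers C3 trans.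
4. Ether 6 comes from an Ir-catalysed branched, enantioselective allylic etherification of 5-iodovanillin 5 with cinnamyl carbonate 4 (sets C2); 4 comes from cross-metathesis of vinylguaiacol pivalate 2 with allyl methyl carbonate 3.
5. Ring order: the three benzene rings are bought; the dihydrofuran ring (O1, C2, C3, C3a, C7a) is the only ring made (step 4); the oxazolidinone is a temporary ring removed in step 8.

Key step: step 4

Remark on the chemistry: the hand of the phosphoramidite ligand in step 3 is chosen from the usual sense of induction for aryl-substituted allyl carbonates ((Sa,S,S)-ligand giving the (S)-branched O-substitution product); should the sense be the opposite, the enantiomeric ligand would be used and nothing else changes.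

**Route**

Step 1
Reactants: 1 2-methoxy-4-vinylphenol
Product: 2 2-methoxy-4-vinylphenyl pivalate
Conditions: PivCl (1.2 equiv), Et3N (1.5 equiv), DMAP (5 mol %), CH2Cl2, 0 °C to rt
Reagents that add atoms: pivaloyl chloride, CC(C)(C)C(Cl)=O
Why: DMAP-catalysed O-acylation of the phenol; the pivalate is chosen because it is electron-withdrawing (it lowers the tendency of the later benzylic ether carbon to ionise) and can be removed by hydride at the end.

Step 2
Reactants: 2 2-methoxy-4-vinylphenyl pivalate; 3 allyl methyl carbonate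
Product: 4 methyl (2E)-3-[3-methoxy-4-(pivaloyloxy)phenyl]prop-2-en-1-yl carbonate
Conditions: 3 (3 equiv), Hoveyda–Grubbs II (3 mol %), CH2Cl2, 40 °C
Reagents that add atoms: none
Why: Olefin cross-metathesis of a styrene with an excess of an allylic carbonate, driven by loss of ethylene and expected to give the thermodynamically preferred E-alkene; no stereocentre is formed.

Step 3
Reactants: 4 methyl (2E)-3-[3-methoxy-4-(pivaloyloxy)phenyl]prop-2-en-1-yl carbonate; 5 5-iodovanillin (4-hydroxy-3-iodo-5-methoxybenzaldehyde)
Product: 6 4-({(1S)-1-[3-methoxy-4-(pivaloyloxy)phenyl]prop-2-en-1-yl}oxy)-3-iodo-5-methoxybenzaldehyde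
Conditions: 5 (1.1 equiv), [Ir(cod)Cl]2 (2 mol %), (Sa,S,S)-Feringa phosphoramidite (4 mol %), TBD (10 mol %), THF, rt; chromatography on Et3N-deactivated silica
Reagents that add atoms: none
Why: Iridium-catalysed asymmetric allylic etherification, in which the aryloxide of 5 (formed by the methoxide released on decarboxylation of the leaving group) attacks the substituted terminus of the (π-allyl)Ir intermediate anti to the metal to give the branched ether; the C2 configuration is set by the cyclometalated chiral phosphoramidite, and the aryl iodide should be inert to Ir(I) at room temperature.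

Step 4
Reactants: 6 4-({(1S)-1-[3-methoxy-4-(pivaloyloxy)phenyl]prop-2-en-1-yl}oxy)-3-iodo-5-methoxybenzaldehyde
Product: 8 (2S,3R)-3-(hydroxymethyl)-7-methoxy-2-[3-methoxy-4-(pivaloyloxy)phenyl]-2,3-dihydrobenzofuran-5-carbaldehyde, via primary hydroperoxide 7 (not isolated)
Conditions: Bu3SnH (2.5 equiv, slow addition), dry air sparge, toluene (0.02 M), 0 °C to rt; aq. KF work-up
Reagents that add atoms: dioxygen (dry air), O=O
Why: Tributylstannyl radical abstracts iodine from C3a, the resulting σ-aryl radical adds to the internal vinyl carbon (the future C3) to form the C3a–C3 bond, and the exocyclic primary radical is captured by O2; the peroxyl radical carries the chain by taking hydrogen from the stannane, and hydroperoxide 7 is reduced by further stannane in the same flask to alcohol 8. The closest known reaction type is the tin hydride/air oxygenative radical cyclisation of 2-iodoaryl allyl ethers to 3-(hydroxymethyl)-2,3-dihydrobenzofurans. The one ring closed is the dihydrofuran ring (C3a, C7a, O1, C2, C3), by a 5-exo-trig closure. The new stereocentre C3 is controlled by the existing C2 centre: in the envelope-like transition state the 2-aryl group sits pseudo-equatorial and the alkene terminus turns away from it, so the CH2O arm should come out trans to the aryl group (2S,3R), the low temperature favouring this, and any cis isomer would be removed by chromatography here, before a phenol is freed. The step needs 5-exo over 6-endo closure (secured by the monosubstituted terminal alkene), ring closure before the aryl radical is quenched (secured by the very fast unimolecular cyclisation against low stannane and oxygen concentrations), and oxygen capture of the primary radical before hydrogen transfer (secured by slow stannane addition into air-saturated dilute solution). The formyl group should survive because iodine abstraction is far faster than stannyl addition to C=O and the stannane intercepts peroxyl radicals before an acyl radical chain can start.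

Step 5
Reactants: 8 (2S,3R)-3-(hydroxymethyl)-7-methoxy-2-[3-methoxy-4-(pivaloyloxy)phenyl]-2,3-dihydrobenzofuran-5-carbaldehyde
Product: 9 {(2S,3R)-5-formyl-7-methoxy-2-[3-methoxy-4-(pivaloyloxy)phenyl]-2,3-dihydrobenzofuran-3-yl}methyl acetate
Conditions: Ac2O (1.5 equiv), pyridine (3 equiv), DMAP (5 mol %), CH2Cl2, 0 °C
Reagents that add atoms: acetic anhydride, CC(=O)OC(C)=O
Why: Standard DMAP-catalysed acetylation of the primary alcohol, which keeps the hydroxyl away from the boron triflate of step 7 and is removed by the hydride of step 8 without a separate step.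

Step 6
Reactants: 10 homovanillic acid (4-hydroxy-3-methoxyphenylacetic acid); 11 (S)-4-benzyl-2-oxazolidinone
Product: 13 (4S)-4-benzyl-3-{2-[3-methoxy-4-(pivaloyloxy)phenyl]acetyl}oxazolidin-2-one, via mixed pivalic anhydride 12 (not isolated)
Conditions: PivCl (2.3 equiv), Et3N (4 equiv), DMAP (5 mol %), THF, −20 to 0 °C; then LiCl (1.2 equiv), 11 (1.0 equiv), rt
Reagents that add atoms: pivaloyl chloride, CC(C)(C)C(Cl)=O
Why: Excess pivaloyl chloride caps the phenol and turns the acid into the mixed pivalic anhydride, which then acylates the LiCl-activated oxazolidinone at the less hindered arylacetyl carbonyl (mixed-anhydride N-acylation).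

Step 7
Reactants: 13 (4S)-4-benzyl-3-{2-[3-methoxy-4-(pivaloyloxy)phenyl]acetyl}oxazolidin-2-one; 9 {(2S,3R)-5-formyl-7-methoxy-2-[3-methoxy-4-(pivaloyloxy)phenyl]-2,3-dihydrobenzofuran-3-yl}methyl acetate
Product: 16 (4S)-4-benzyl-3-[(2S,3S)-3-{(2S,3R)-3-(acetoxymethyl)-7-methoxy-2-[3-methoxy-4-(pivaloyloxy)phenyl]-2,3-dihydrobenzofuran-5-yl}-3-hydroxy-2-[3-methoxy-4-(pivaloyloxy)phenyl]propanoyl]oxazolidin-2-one, via Z-boron enolate 14 (not isolated), via boron aldolate 15 (not isolated)
Conditions: 13 (1.3 equiv), Bu2BOTf (1.4 equiv), iPr2NEt (1.6 equiv), CH2Cl2, −78 to 0 °C; then 9, −78 to 0 °C; pH 7 buffer, MeOH, 30% H2O2, 0 °C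
Reagents that add atoms: dibutylboron triflate, CCCCB(CCCC)OS(=O)(=O)C(F)(F)F (its boron is present only in 14 and 15)
Why: Evans syn-aldol reaction, in which the Z-boron enolate reacts through a closed Zimmerman–Traxler chair with the aldehyde approaching the enolate face opposite the benzyl group of the dipole-opposed auxiliary; both new stereocentres (2S,3S, syn) are therefore set by the auxiliary, and the remote ring stereocentres should not interfere.

Step 8
Reactants: 16 (4S)-4-benzyl-3-[(2S,3S)-3-{(2S,3R)-3-(acetoxymethyl)-7-methoxy-2-[3-methoxy-4-(pivaloyloxy)phenyl]-2,3-dihydrobenzofuran-5-yl}-3-hydroxy-2-[3-methoxy-4-(pivaloyloxy)phenyl]propanoyl]oxazolidin-2-one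
Product: 17 (1S,2R)-1-[(2S,3R)-2-(4-hydroxy-3-methoxyphenyl)-3-(hydroxymethyl)-7-methoxy-2,3-dihydrobenzofuran-5-yl]-2-(4-hydroxy-3-methoxyphenyl)propane-1,3-diol
Conditions: LiBH4 (10 equiv), THF–MeOH, 0 °C to rt; aq. NH4Cl/Rochelle salt work-up at about pH 7
Reagents that add atoms: none
Why: Hydride reduction in which LiBH4 reduces the exocyclic imide carbonyl to the primary alcohol with release of the auxiliary and also cleaves the primary acetate and the two activated aryl pivalates; no stereocentre is touched (the label at the aryl-bearing carbon changes from S to R only through the CIP priorities), and the neutral work-up protects the electron-rich benzylic alcohol.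

**Compound list**
1 | 2-methoxy-4-vinylphenol | COc1cc(C=C)ccc1O | starting material
2 | 2-methoxy-4-vinylphenyl pivalate | COc1cc(C=C)ccc1OC(=O)C(C)(C)C | intermediate
3 | allyl methyl carbonate | C=CCOC(=O)OC | starting material
4 | methyl (2E)-3-[3-methoxy-4-(pivaloyloxy)phenyl]prop-2-en-1-yl carbonate | COC(=O)OC/C=C/c1ccc(OC(=O)C(C)(C)C)c(OC)c1 | intermediate
5 | 5-iodovanillin (4-hydroxy-3-iodo-5-methoxybenzaldehyde) | COc1cc(C=O)cc(I)c1O | starting material
6 | 4-({(1S)-1-[3-methoxy-4-(pivaloyloxy)phenyl]prop-2-en-1-yl}oxy)-3-iodo-5-methoxybenzaldehyde | COc1cc(C=O)cc(I)c1O[C@@H](C=C)c1ccc(OC(=O)C(C)(C)C)c(OC)c1 | intermediate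
7 | (2S,3R)-3-(hydroperoxymethyl)-7-methoxy-2-[3-methoxy-4-(pivaloyloxy)phenyl]-2,3-dihydrobenzofuran-5-carbaldehyde (not isolated) | COc1cc([C@H]2Oc3c(OC)cc(C=O)cc3[C@@H]2COO)ccc1OC(=O)C(C)(C)C | intermediate
8 | (2S,3R)-3-(hydroxymethyl)-7-methoxy-2-[3-methoxy-4-(pivaloyloxy)phenyl]-2,3-dihydrobenzofuran-5-carbaldehyde | COc1cc([C@H]2Oc3c(OC)cc(C=O)cc3[C@@H]2CO)ccc1OC(=O)C(C)(C)C | intermediate
9 | {(2S,3R)-5-formyl-7-methoxy-2-[3-methoxy-4-(pivaloyloxy)phenyl]-2,3-dihydrobenzofuran-3-yl}methyl acetate | COc1cc([C@H]2Oc3c(OC)cc(C=O)cc3[C@@H]2COC(C)=O)ccc1OC(=O)C(C)(C)C | intermediate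
10 | homovanillic acid | COc1cc(CC(=O)O)ccc1O | starting material
11 | (S)-4-benzyl-2-oxazolidinone | O=C1OC[C@H](Cc2ccccc2)N1 | starting material
12 | 2-[3-methoxy-4-(pivaloyloxy)phenyl]acetic pivalic anhydride (not isolated) | COc1cc(CC(=O)OC(=O)C(C)(C)C)ccc1OC(=O)C(C)(C)C | intermediate
13 | (4S)-4-benzyl-3-{2-[3-methoxy-4-(pivaloyloxy)phenyl]acetyl}oxazolidin-2-one | COc1cc(CC(=O)N2[C@@H](Cc3ccccc3)COC2=O)ccc1OC(=O)C(C)(C)C | intermediate
14 | Z-(O)-dibutylboron enolate of 13 (not isolated) | CCCCB(CCCC)O/C(=C\c1ccc(OC(=O)C(C)(C)C)c(OC)c1)N1[C@@H](Cc2ccccc2)COC1=O | intermediate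
15 | O-dibutylboryl aldolate of 16 (not isolated) | COc1cc([C@H]2Oc3c(OC)cc([C@@H](OB(CCCC)CCCC)[C@@H](C(=O)N4[C@@H](Cc5ccccc5)COC4=O)c4ccc(OC(=O)C(C)(C)C)c(OC)c4)cc3[C@@H]2COC(C)=O)ccc1OC(=O)C(C)(C)C | intermediate
16 | (4S)-4-benzyl-3-[(2S,3S)-3-{(2S,3R)-3-(acetoxymethyl)-7-methoxy-2-[3-methoxy-4-(pivaloyloxy)phenyl]-2,3-dihydrobenzofuran-5-yl}-3-hydroxy-2-[3-methoxy-4-(pivaloyloxy)phenyl]propanoyl]oxazolidin-2-one | COc1cc([C@H]2Oc3c(OC)cc([C@@H](O)[C@@H](C(=O)N4[C@@H](Cc5ccccc5)COC4=O)c4ccc(OC(=O)C(C)(C)C)c(OC)c4)cc3[C@@H]2COC(C)=O)ccc1OC(=O)C(C)(C)C | intermediate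
17 | (1S,2R)-1-[(2S,3R)-2-(4-hydroxy-3-methoxyphenyl)-3-(hydroxymethyl)-7-methoxy-2,3-dihydrobenzofuran-5-yl]-2-(4-hydroxy-3-methoxyphenyl)propane-1,3-diol | COc1cc([C@H]2Oc3c(OC)cc([C@@H](O)[C@@H](CO)c4ccc(O)c(OC)c4)cc3[C@@H]2CO)ccc1O | target

**Totals**
Total step count: 8. Longest linear sequence: 7 steps (steps 1, 2, 3, 4, 5, 7, 8).

**Three steps most likely to fail**

Step 4. The processes at risk are hydrogen-atom transfer from the stannane to the cyclised primary radical before oxygen capture (over-reduction to the 3-methyl compound), chain oxidation of the formyl group under air, and facial selectivity lower than hoped. Fallback: the fallback sets out from 6 and replaces the oxygen chain by capture with a persistent nitroxide under exclusion of air. Treatment of 6 with Bu3SnH and TEMPO in toluene at 60–70 °C should give, by the same 5-exo closure followed by radical–radical coupling, the alkoxyamine (2S,3R)-7-methoxy-2-[3-methoxy-4-(pivaloyloxy)phenyl]-3-{[(2,2,6,6-tetramethylpiperidin-1-yl)oxy]methyl}-2,3-dihydrobenzofuran-5-carbaldehyde F1. Reductive N–O cleavage of F1 with zinc in AcOH–THF–H2O at 40–50 °C should then deliver the alcohol, and the route is rejoined at 8.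

Step 3. The processes at risk are re-ionisation of the branched ether by the catalyst (the aryloxide of 5 is a good leaving group), which would erode the branched regiochemistry and the enantiomeric purity, and sluggish attack by the doubly ortho-substituted aryloxide. Fallback: the fallback sets out from 4 and forms the aryl–O–C2 bond by SN2 displacement instead. Iridium-catalysed allylic hydroxylation of 4 with aqueous KHCO3 and the enantiomeric (Ra,R,R)-phosphoramidite should give (R)-1-[3-methoxy-4-(pivaloyloxy)phenyl]prop-2-en-1-ol F2, whose product is an alcohol and cannot re-ionise. Mitsunobu etherification of F2 with the acidic phenol 5 (PPh3, DIAD, toluene, −20 to 0 °C) should then proceed with inversion, and the route is rejoined at 6.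

Step 8. The process at risk is incomplete hydride cleavage of the hindered aryl pivalates, leaving partly acylated material, with retro-aldol loss on prolonged exposure to the basic borohydride medium. Fallback: the fallback sets out from 16 and separates the two tasks. A short reduction with LiBH4 (3 equiv) in THF with a little water at 0 °C should remove only the auxiliary and the acetate and give the bis-pivalate (1S,2R)-1-{(2S,3R)-3-(hydroxymethyl)-7-methoxy-2-[3-methoxy-4-(pivaloyloxy)phenyl]-2,3-dihydrobenzofuran-5-yl}-2-[3-methoxy-4-(pivaloyloxy)phenyl]propane-1,3-diol F3. Methanolysis of F3 with K2CO3 in MeOH at 0 °C should then free both phenols (partly deacylated material converges as well), and the route is rejoined at 17.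

**Further compounds**
F1 | step 4 | (2S,3R)-7-methoxy-2-[3-methoxy-4-(pivaloyloxy)phenyl]-3-{[(2,2,6,6-tetramethylpiperidin-1-yl)oxy]methyl}-2,3-dihydrobenzofuran-5-carbaldehyde | COc1cc([C@H]2Oc3c(OC)cc(C=O)cc3[C@@H]2CON4C(C)(C)CCCC4(C)C)ccc1OC(=O)C(C)(C)C
F2 | step 3 | (R)-1-[3-methoxy-4-(pivaloyloxy)phenyl]prop-2-en-1-ol | O[C@H](C=C)c1ccc(OC(=O)C(C)(C)C)c(OC)c1
F3 | step 8 | (1S,2R)-1-{(2S,3R)-3-(hydroxymethyl)-7-methoxy-2-[3-methoxy-4-(pivaloyloxy)phenyl]-2,3-dihydrobenzofuran-5-yl}-2-[3-methoxy-4-(pivaloyloxy)phenyl]propane-1,3-diol | COc1cc([C@H]2Oc3c(OC)cc([C@@H](O)[C@@H](CO)c4ccc(OC(=O)C(C)(C)C)c(OC)c4)cc3[C@@H]2CO)ccc1OC(=O)C(C)(C)C
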